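**Retrosynthetic overview**
1. Target 31 ⇐ trienolide 30 by a last peracid epoxidation of the C1=C10 alkene; 30 ⇐ alcohol 26 + glycidic acid 29 (from tiglyl alcohol by Sharpless epoxidation).
2. Key step: the C7–C8 bond, made by SmI2 ketyl-radical 10-exo cyclisation of aldehyde 21 onto its own butenolide. It closes the carbocycle and sets C7 and C8; the samarium enolate is trapped with Eschenmoser's salt, which supplies C13.
3. 21 ⇐ Z-enal 16 + methyl propiolate (zinc–ProPhenol alkynylation sets C6; Lindlar reduction and lactonisation give the butenolide).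
4. 16 ⇐ C3–C4 asymmetric Nozaki–Hiyama–Kishi coupling of Z-vinyl iodide 4 (from but-2-yn-1-ol) with aldehyde 11 (but-3-yn-1-ol + AlMe3 + oxirane); the benzoate comes from benzaldehyde.
5. Ring order: butenolide (lactone ring) → ten-membered carbocycle (radical step) → side-chain oxirane (made separately, attached as the acid) → ring epoxide last.

Assumption: ring carbons carry germacrane locants (C1–C10 ring, C11–C13 lactone arm, C14 on C10, C15 on C4); the target is read from the SMILES as (1R,3S,6R,7R,8R,10R), 4Z, with a (2S,3R)-2,3-dimethyloxirane-2-carboxylate on O8.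

**Route**

Step 1
Reactants: 1 but-2-yn-1-ol
Product: 3 (2Z)-3-iodobut-2-en-1-ol, via sodium alkenylaluminate 2 (not isolated)
Conditions: NaAlH2(OCH2CH2OCH3)2, THF, 0 °C to rt; then I2, −78 °C to 0 °C
Reagents that add atoms: iodine, II
Why: Alkoxide-directed trans-hydroalumination puts aluminium on C3 and iodinolysis goes with retention, giving the Z vinyl iodide that becomes the 4Z alkene (Corey hydroalumination–iodination).

Step 2
Reactants: 3 (2Z)-3-iodobut-2-en-1-ol
Product: 4 tert-butyl{[(2Z)-3-iodobut-2-en-1-yl]oxy}dimethylsilane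
Conditions: TBSCl, imidazole, CH2Cl2, 0 °C to rt
Reagents that add atoms: tert-butyldimethylsilyl chloride, CC(C)(C)[Si](C)(C)Cl
Why: Standard silylation of a primary alcohol; the alkene geometry is untouched.

Step 3
Reactants: 5 but-3-yn-1-ol
Product: 6 tert-butyl(but-3-yn-1-yloxy)dimethylsilane
Conditions: TBSCl, imidazole, CH2Cl2, 0 °C to rt
Reagents that add atoms: tert-butyldimethylsilyl chloride, CC(C)(C)[Si](C)(C)Cl
Why: Standard silylation; masks the future C8 oxygen through the organometallic steps.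

Step 4
Reactants: 6 tert-butyl(but-3-yn-1-yloxy)dimethylsilane; 7 oxirane
Product: 10 (3E)-6-{[tert-butyl(dimethyl)silyl]oxy}-4-methylhex-3-en-1-ol, via alkenyldimethylalane 8 (not isolated), via lithium alkenylalanate 9 (not isolated)
Conditions: AlMe3, Cp2ZrCl2 (25 mol%), CH2Cl2, 0 °C to rt; then n-BuLi, THF/hexane, −78 to 0 °C; then oxirane, −78 °C to rt
Reagents that add atoms: trimethylaluminium, C[Al](C)C
Why: Negishi zirconium-catalysed methylalumination is syn with methyl on the internal carbon, fixing the E trisubstituted alkene (future C1=C10); the lithium alanate then opens oxirane with retention of geometry.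

Step 5
Reactants: 10 (3E)-6-{[tert-butyl(dimethyl)silyl]oxy}-4-methylhex-3-en-1-ol
Product: 11 (3E)-6-{[tert-butyl(dimethyl)silyl]oxy}-4-methylhex-3-enal
Conditions: Dess–Martin periodinane, NaHCO3, CH2Cl2, 0 °C; used crude at once
Reagents that add atoms: none
Why: Buffered Dess–Martin oxidation gives the β,γ-unsaturated aldehyde without conjugation of the alkene.

Step 6
Reactants: 4 tert-butyl{[(2Z)-3-iodobut-2-en-1-yl]oxy}dimethylsilane; 11 (3E)-6-{[tert-butyl(dimethyl)silyl]oxy}-4-methylhex-3-enal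
Product: 12 (2Z,4S,6E)-1,9-bis{[tert-butyl(dimethyl)silyl]oxy}-3,7-dimethylnona-2,6-dien-4-ol
Conditions: CrCl2, NiCl2 (2 mol%), Kishi oxazoline–sulfonamide ligand (antipode giving 4S), Et3N, THF, rt
Reagents that add atoms: none
Why: Asymmetric Nozaki–Hiyama–Kishi coupling: the alkenylchromium reagent forms with retention of Z geometry and adds to the aldehyde, and the chiral chromium–sulfonamide complex sets the 4S carbinol (target C3) by reagent control.

Step 7
Reactants: 12 (2Z,4S,6E)-1,9-bis{[tert-butyl(dimethyl)silyl]oxy}-3,7-dimethylnona-2,6-dien-4-ol; 13 benzaldehyde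
Product: 14 (2Z,4S,6E)-1,9-bis{[tert-butyl(dimethyl)silyl]oxy}-3,7-dimethylnona-2,6-dien-4-yl benzoate
Conditions: PhCHO (3 equiv), 1,3-dimesitylimidazolium chloride (10 mol%), DBU, 3,3',5,5'-tetra-tert-butyl-4,4'-diphenoquinone, THF, rt
Reagents that add atoms: none
Why: NHC-catalysed oxidative esterification: the Breslow intermediate of benzaldehyde is oxidised by the quinone to an acyl azolium that acylates the secondary alcohol; the stereocentre is not touched.

Step 8
Reactants: 14 (2Z,4S,6E)-1,9-bis{[tert-butyl(dimethyl)silyl]oxy}-3,7-dimethylnona-2,6-dien-4-yl benzoate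
Product: 15 (2Z,4S,6E)-1,9-dihydroxy-3,7-dimethylnona-2,6-dien-4-yl benzoate
Conditions: HF·pyridine, THF/pyridine, 0 °C to rt
Reagents that add atoms: none
Why: Fluoride desilylation of both primary silyl ethers under mildly acidic conditions, which avoids base-induced benzoate migration.

Step 9
Reactants: 15 (2Z,4S,6E)-1,9-dihydroxy-3,7-dimethylnona-2,6-dien-4-yl benzoate
Product: 16 (2Z,4S,6E)-9-hydroxy-3,7-dimethyl-1-oxonona-2,6-dien-4-yl benzoate
Conditions: MnO2 (activated, excess), CH2Cl2, rt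
Reagents that add atoms: none
Why: MnO2 oxidises only the allylic primary alcohol and keeps the Z geometry; the homoallylic alcohol is left alone.

Step 10
Reactants: 16 (2Z,4S,6E)-9-hydroxy-3,7-dimethyl-1-oxonona-2,6-dien-4-yl benzoate; 17 methyl propiolate
Product: 18 methyl (4R,5Z,7S,9E)-7-(benzoyloxy)-4,12-dihydroxy-6,10-dimethyldodeca-5,9-dien-2-ynoate
Conditions: Me2Zn (4 equiv), (S,S)-ProPhenol (20 mol%), Ph3PO (40 mol%), toluene, 0 °C
Reagents that add atoms: none
Why: Trost zinc–ProPhenol alkynylation of the enal: the dinuclear zinc catalyst delivers the zinc acetylide to one aldehyde face and sets the 4R carbinol (target C6) by catalyst control.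

Step 11
Reactants: 18 methyl (4R,5Z,7S,9E)-7-(benzoyloxy)-4,12-dihydroxy-6,10-dimethyldodeca-5,9-dien-2-ynoate
Product: 20 (1Z,3S,5E)-8-hydroxy-2,6-dimethyl-1-[(2S)-5-oxo-2,5-dihydrofuran-2-yl]octa-1,5-dien-3-yl benzoate, via Z-enoate 19 (not isolated)
Conditions: H2 (1 atm), Pd/CaCO3–Pb(OAc)2 (Lindlar), quinoline, EtOAc, rt; then PPTS (cat.), CH2Cl2, rt
Reagents that add atoms: none
Why: Lindlar semihydrogenation gives the Z-enoate, whose ester sits cis to the hydroxyl and lactonises to the butenolide; no stereocentre is changed (the descriptor changes by CIP priority only).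

Step 12
Reactants: 20 (1Z,3S,5E)-8-hydroxy-2,6-dimethyl-1-[(2S)-5-oxo-2,5-dihydrofuran-2-yl]octa-1,5-dien-3-yl benzoate
Product: 21 (1Z,3S,5E)-2,6-dimethyl-8-oxo-1-[(2S)-5-oxo-2,5-dihydrofuran-2-yl]octa-1,5-dien-3-yl benzoate
Conditions: Dess–Martin periodinane, NaHCO3, CH2Cl2, 0 °C; used at once
Reagents that add atoms: none
Why: Neutral Dess–Martin oxidation of the primary alcohol; the base-sensitive γ-alkenyl butenolide survives.

Step 13
Reactants: 21 (1Z,3S,5E)-2,6-dimethyl-8-oxo-1-[(2S)-5-oxo-2,5-dihydrofuran-2-yl]octa-1,5-dien-3-yl benzoate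
Product: 24 (3S,6R,7R,8R,1(10)E,4Z)-3-(benzoyloxy)-13-(dimethylamino)-8-hydroxy-11,13-dihydrogermacra-1(10),4-dien-12,6-olide, via samarium ketyl radical 22 (not isolated), via samarium enolate 23 (not isolated)
Conditions: SmI2 (2.5 equiv), THF, −78 °C, 21 added by syringe pump (final 0.002 M), then −40 °C; then CH2=N(CH3)2+ I− (4 equiv), −40 °C to rt
Reagents that add atoms: N,N-dimethylmethyleneiminium iodide (Eschenmoser's salt), C[N+](C)=C.[I-]
Why: Proposed new method: SmI2 turns the aldehyde into a samarium ketyl radical that adds 10-exo-trig to C7 of the butenolide anti to the C6 substituent (trans lactone, 7R) through a transition state in which trivalent samarium bridges the ketyl oxygen and the lactone carbonyl with the C9 chain outside (8R), a second SmI2 reduces the α-radical to the samarium enolate and this is aminomethylated; the closest known chemistry is the Fukuzawa–Molander SmI2 ketyl–olefin coupling of aldehydes with acrylates and butenolides (five- to eight-membered rings) with aldol-type trapping of the samarium enolate, extended here to a ten-membered ring in aprotic THF at high dilution, where the ketyl has no faster unimolecular exit.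

Step 14
Reactants: 24 (3S,6R,7R,8R,1(10)E,4Z)-3-(benzoyloxy)-13-(dimethylamino)-8-hydroxy-11,13-dihydrogermacra-1(10),4-dien-12,6-olide
Product: 26 (3S,6R,7R,8R,1(10)E,4Z)-3-(benzoyloxy)-8-hydroxygermacra-1(10),4,11(13)-trien-12,6-olide, via trimethylammonium iodide 25 (not isolated)
Conditions: MeI (excess), CH2Cl2/MeCN, rt; then aq. NaHCO3, EtOAc, rt
Reagents that add atoms: none
Why: Exhaustive methylation of the Mannich base and E1cB loss of trimethylamine give the exocyclic methylene (Eschenmoser α-methylenation); the C11 centre disappears and the others are untouched.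

Step 15
Reactants: 27 (2E)-2-methylbut-2-en-1-ol
Product: 28 [(2R,3R)-2,3-dimethyloxiran-2-yl]methanol
Conditions: Ti(OiPr)4 (10 mol%), D-(−)-diethyl tartrate, t-BuOOH, 4 Å MS, CH2Cl2, −20 °C
Reagents that add atoms: tert-butyl hydroperoxide, CC(C)(C)OO
Why: Sharpless asymmetric epoxidation: the titanium–D-tartrate complex delivers oxygen to the alkene face that gives the (2R,3R) epoxy alcohol, stereospecifically syn.

Step 16
Reactants: 28 [(2R,3R)-2,3-dimethyloxiran-2-yl]methanol
Product: 29 (2S,3R)-2,3-dimethyloxirane-2-carboxylic acid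
Conditions: RuCl3 (2 mol%), NaIO4, MeCN/EtOAc/H2O, rt
Reagents that add atoms: water, O; sodium periodate, [Na+].[O-]I(=O)(=O)=O
Why: Sharpless RuO4 oxidation of the primary alcohol to the acid; no stereocentre is touched (C2 changes from R to S by CIP priority only).

Step 17
Reactants: 26 (3S,6R,7R,8R,1(10)E,4Z)-3-(benzoyloxy)-8-hydroxygermacra-1(10),4,11(13)-trien-12,6-olide; 29 (2S,3R)-2,3-dimethyloxirane-2-carboxylic acid
Product: 30 (3S,6R,7R,8R,1(10)E,4Z)-3-(benzoyloxy)-8-{[(2S,3R)-2,3-dimethyloxiran-2-yl]carbonyloxy}germacra-1(10),4,11(13)-trien-12,6-olide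
Conditions: DCC, DMAP (20 mol%), CH2Cl2, 0 °C to rt
Reagents that add atoms: none
Why: Steglich esterification of the secondary alcohol; the acid has a quaternary α-carbon, so nothing can epimerise.

Step 18
Reactants: 30 (3S,6R,7R,8R,1(10)E,4Z)-3-(benzoyloxy)-8-{[(2S,3R)-2,3-dimethyloxiran-2-yl]carbonyloxy}germacra-1(10),4,11(13)-trien-12,6-olide
Product: 31 (1R,3S,6R,7R,8R,10R,4Z)-3-(benzoyloxy)-1,10-epoxy-8-{[(2S,3R)-2,3-dimethyloxiran-2-yl]carbonyloxy}germacra-4,11(13)-dien-12,6-olide
Conditions: mCPBA (1.2 equiv), NaHCO3, CH2Cl2, 0 °C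
Reagents that add atoms: 3-chloroperoxybenzoic acid, OOC(=O)c1cccc(Cl)c1
Why: Prilezhaev epoxidation: only the C1=C10 alkene is electron-rich (C4=C5 carries two allylic acyloxy groups, the enoate is electron-poor), and attack from the exposed outer face of the ten-membered ring is expected to give the trans (1R,10R) epoxide by stereospecific syn addition.

**Compound list**
1 | but-2-yn-1-ol | CC#CCO | starting material
2 | sodium alkenylaluminate (five-membered O–Al–C(CH3)=CH–CH2 ring, two 2-methoxyethoxy groups on Al) | [Na+].CC1=CCO[Al-]1(OCCOC)OCCOC | intermediate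
3 | (2Z)-3-iodobut-2-en-1-ol | C/C(I)=C/CO | intermediate
4 | tert-butyl{[(2Z)-3-iodobut-2-en-1-yl]oxy}dimethylsilane | C/C(I)=C/CO[Si](C)(C)C(C)(C)C | intermediate
5 | but-3-yn-1-ol | C#CCCO | starting material
6 | tert-butyl(but-3-yn-1-yloxy)dimethylsilane | C#CCCO[Si](C)(C)C(C)(C)C | intermediate
7 | oxirane | C1CO1 | starting material
8 | [(1E)-4-{[tert-butyl(dimethyl)silyl]oxy}-2-methylbut-1-en-1-yl]dimethylalumane | C[Al](C)/C=C(\C)CCO[Si](C)(C)C(C)(C)C | intermediate
9 | lithium butyl[(1E)-4-{[tert-butyl(dimethyl)silyl]oxy}-2-methylbut-1-en-1-yl]dimethylaluminate | [Li+].CCCC[Al-](C)(C)/C=C(\C)CCO[Si](C)(C)C(C)(C)C | intermediate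
10 | (3E)-6-{[tert-butyl(dimethyl)silyl]oxy}-4-methylhex-3-en-1-ol | OCC/C=C(\C)CCO[Si](C)(C)C(C)(C)C | intermediate
11 | (3E)-6-{[tert-butyl(dimethyl)silyl]oxy}-4-methylhex-3-enal | O=CC/C=C(\C)CCO[Si](C)(C)C(C)(C)C | intermediate
12 | (2Z,4S,6E)-1,9-bis{[tert-butyl(dimethyl)silyl]oxy}-3,7-dimethylnona-2,6-dien-4-ol | CC(C)(C)[Si](C)(C)OC/C=C(/C)[C@@H](O)C/C=C(\C)CCO[Si](C)(C)C(C)(C)C | intermediate
13 | benzaldehyde | O=Cc1ccccc1 | starting material
14 | (2Z,4S,6E)-1,9-bis{[tert-butyl(dimethyl)silyl]oxy}-3,7-dimethylnona-2,6-dien-4-yl benzoate | CC(C)(C)[Si](C)(C)OC/C=C(/C)[C@@H](OC(=O)c1ccccc1)C/C=C(\C)CCO[Si](C)(C)C(C)(C)C | intermediate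
15 | (2Z,4S,6E)-1,9-dihydroxy-3,7-dimethylnona-2,6-dien-4-yl benzoate | OC/C=C(/C)[C@@H](OC(=O)c1ccccc1)C/C=C(\C)CCO | intermediate
16 | (2Z,4S,6E)-9-hydroxy-3,7-dimethyl-1-oxonona-2,6-dien-4-yl benzoate | O=C/C=C(/C)[C@@H](OC(=O)c1ccccc1)C/C=C(\C)CCO | intermediate
17 | methyl propiolate (methyl prop-2-ynoate) | C#CC(=O)OC | starting material
18 | methyl (4R,5Z,7S,9E)-7-(benzoyloxy)-4,12-dihydroxy-6,10-dimethyldodeca-5,9-dien-2-ynoate | O[C@@H](C#CC(=O)OC)/C=C(/C)[C@@H](OC(=O)c1ccccc1)C/C=C(\C)CCO | intermediate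
19 | methyl (2Z,4S,5Z,7S,9E)-7-(benzoyloxy)-4,12-dihydroxy-6,10-dimethyldodeca-2,5,9-trienoate | O[C@@H](/C=C\C(=O)OC)/C=C(/C)[C@@H](OC(=O)c1ccccc1)C/C=C(\C)CCO | intermediate
20 | (1Z,3S,5E)-8-hydroxy-2,6-dimethyl-1-[(2S)-5-oxo-2,5-dihydrofuran-2-yl]octa-1,5-dien-3-yl benzoate | O=C1O[C@@H](C=C1)/C=C(/C)[C@@H](OC(=O)c1ccccc1)C/C=C(\C)CCO | intermediate
21 | (1Z,3S,5E)-2,6-dimethyl-8-oxo-1-[(2S)-5-oxo-2,5-dihydrofuran-2-yl]octa-1,5-dien-3-yl benzoate | O=C1O[C@@H](C=C1)/C=C(/C)[C@@H](OC(=O)c1ccccc1)C/C=C(\C)CC=O | intermediate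
22 | samarium ketyl radical of 21 (radical on C8, O–SmI2) | O=C1O[C@@H](C=C1)/C=C(/C)[C@@H](OC(=O)c1ccccc1)C/C=C(\C)C[CH]O[Sm](I)I | intermediate
23 | cyclised bis(diiodosamarium) C8-alkoxide and lactone enolate (3S,6R,7R,8R) | C1=C(O[Sm](I)I)O[C@@H]2/C=C(/C)[C@@H](OC(=O)c3ccccc3)C/C=C(\C)C[C@@H](O[Sm](I)I)[C@@H]12 | intermediate
24 | (3S,6R,7R,8R,1(10)E,4Z)-3-(benzoyloxy)-13-(dimethylamino)-8-hydroxy-11,13-dihydrogermacra-1(10),4-dien-12,6-olide; ten-membered carbocycle trans-fused to the γ-lactone, C11 epimers (centre removed in step 14) | CN(C)CC1C(=O)O[C@@H]2/C=C(/C)[C@@H](OC(=O)c3ccccc3)C/C=C(\C)C[C@@H](O)[C@@H]12 | intermediate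
25 | N,N,N-trimethylammonium iodide of 24 | C[N+](C)(C)CC1C(=O)O[C@@H]2/C=C(/C)[C@@H](OC(=O)c3ccccc3)C/C=C(\C)C[C@@H](O)[C@@H]12.[I-] | intermediate
26 | (3S,6R,7R,8R,1(10)E,4Z)-3-(benzoyloxy)-8-hydroxygermacra-1(10),4,11(13)-trien-12,6-olide | C=C1C(=O)O[C@@H]2/C=C(/C)[C@@H](OC(=O)c3ccccc3)C/C=C(\C)C[C@@H](O)[C@@H]12 | intermediate
27 | (2E)-2-methylbut-2-en-1-ol (tiglyl alcohol) | C/C=C(\C)CO | starting material
28 | [(2R,3R)-2,3-dimethyloxiran-2-yl]methanol | OC[C@@]1(C)O[C@@H]1C | intermediate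
29 | (2S,3R)-2,3-dimethyloxirane-2-carboxylic acid | OC(=O)[C@@]1(C)O[C@@H]1C | intermediate
30 | (3S,6R,7R,8R,1(10)E,4Z)-3-(benzoyloxy)-8-{[(2S,3R)-2,3-dimethyloxiran-2-yl]carbonyloxy}germacra-1(10),4,11(13)-trien-12,6-olide | C=C1C(=O)O[C@@H]2/C=C(/C)[C@@H](OC(=O)c3ccccc3)C/C=C(\C)C[C@@H](OC(=O)[C@@]3(C)O[C@@H]3C)[C@@H]12 | intermediate
31 | CNP0324463.4: (1R,3S,6R,7R,8R,10R,4Z)-3-(benzoyloxy)-1,10-epoxy-8-{[(2S,3R)-2,3-dimethyloxiran-2-yl]carbonyloxy}germacra-4,11(13)-dien-12,6-olide | C=C1C(=O)O[C@@H]2/C=C(/C)[C@@H](OC(=O)c3ccccc3)C[C@H]3O[C@]3(C)C[C@@H](OC(=O)[C@@]3(C)O[C@@H]3C)[C@@H]12 | target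

**Totals and risks**

Total step count: 18. Longest linear sequence: 14 steps (5 → 6 → 10 → 11 → 12 → 14 → 15 → 16 → 18 → 20 → 21 → 24 → 26 → 30 → 31).

The three steps most likely to fail:

Step 13 (radical macrocyclisation). The ten-membered closure may lose to pinacol coupling or to SmI2 reduction of the butenolide or benzoate, the C8 configuration rests on an untested chelate model, and the enolate trapping is unproven. The fallback sets out from alcohol 20 and replaces stoichiometric reductive ketyl chemistry by a redox-neutral, catalytic C–H alkylation. Irradiation of 20 with [Ir(dF(CF3)ppy)2(dtbbpy)]PF6, quinuclidine and Bu4N H2PO4 in MeCN at high dilution (blue light) forms the α-hydroxyalkyl radical at C8 by hydrogen-atom transfer, at very low concentration and with no reductant in the flask. Its cyclisation onto the butenolide gives (3S,6R,7R,8R,1(10)E,4Z)-3-(benzoyloxy)-8-hydroxy-11,13-dihydrogermacra-1(10),4-dien-12,6-olide F1. Treatment of this with LDA (2.2 equiv) and then Eschenmoser's salt comes back to the route at 24. If only C8 is wrong, it can be inverted at the stage of 26 by a Mitsunobu esterification with 29.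

Step 18 (face of the ring epoxidation). The outcome depends on which conformer of the acylated macrocycle the peracid meets. The fallback sets out from alcohol 26 and epoxidises before acylation under reagent control: Shi's fructose-derived ketone (enantiomer chosen for the 1R,10R face) with Oxone, or hydroxyl-directed VO(acac)2/t-BuOOH if the ring conformation allows. This gives (1R,3S,6R,7R,8R,10R,4Z)-3-(benzoyloxy)-1,10-epoxy-8-hydroxygermacra-4,11(13)-dien-12,6-olide F2, which is esterified with acid 29 (DCC, DMAP) and comes back to the route at 31.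

Step 6 (asymmetric Nozaki–Hiyama–Kishi coupling). Ligand control with a hindered Z-trisubstituted alkenylchromium and an enolisable β,γ-unsaturated aldehyde may be modest. The fallback sets out from 4 and 11 and moves the stereocontrol to a ketone reduction. The ligand-free CrCl2/NiCl2 coupling gives (2Z,4RS,6E)-1,9-bis{[tert-butyl(dimethyl)silyl]oxy}-3,7-dimethylnona-2,6-dien-4-ol F3. Dess–Martin oxidation gives (2Z,6E)-1,9-bis{[tert-butyl(dimethyl)silyl]oxy}-3,7-dimethylnona-2,6-dien-4-one F4. Reduction with (R)-2-methyl-CBS-oxazaborolidine and BH3·SMe2 (alkenyl as the large group) comes back to the route at 12.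

**Further compounds**
F1 | step 13 | (3S,6R,7R,8R,1(10)E,4Z)-3-(benzoyloxy)-8-hydroxy-11,13-dihydrogermacra-1(10),4-dien-12,6-olide | C1C(=O)O[C@@H]2/C=C(/C)[C@@H](OC(=O)c3ccccc3)C/C=C(\C)C[C@@H](O)[C@@H]12
F2 | step 18 | (1R,3S,6R,7R,8R,10R,4Z)-3-(benzoyloxy)-1,10-epoxy-8-hydroxygermacra-4,11(13)-dien-12,6-olide | C=C1C(=O)O[C@@H]2/C=C(/C)[C@@H](OC(=O)c3ccccc3)C[C@H]3O[C@]3(C)C[C@@H](O)[C@@H]12
F3 | step 6 | (2Z,4RS,6E)-1,9-bis{[tert-butyl(dimethyl)silyl]oxy}-3,7-dimethylnona-2,6-dien-4-ol | CC(C)(C)[Si](C)(C)OC/C=C(/C)C(O)C/C=C(\C)CCO[Si](C)(C)C(C)(C)C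
F4 | step 6 | (2Z,6E)-1,9-bis{[tert-butyl(dimethyl)silyl]oxy}-3,7-dimethylnona-2,6-dien-4-one | CC(C)(C)[Si](C)(C)OC/C=C(/C)C(=O)C/C=C(\C)CCO[Si](C)(C)C(C)(C)C
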